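## Structural features

The target is a 2-aryl-3-(hydroxymethyl)-2,3-dihydrobenzofuran. Ring A is a benzene ring carrying O1, a methoxy group at C7 and an (E)-3-hydroxyprop-1-enyl chain at C5; it is fused to the dihydrofuran ring (O1, C2, C3, C3a, C7a). C2 carries ring B, a 4-hydroxy-3,5-dimethoxyphenyl group, and C3 carries the one-carbon arm C9 as CH2OH. The only stereocentres, C2 (R) and C3 (S), are adjacent and trans: ring B and the C9 arm lie on opposite faces of the five-membered ring. C2 is a benzylic ether flanked by O1 and by an electron-rich aryl group with a para oxygen, so it ionises easily under acid; this makes C2 correctable (ring closure favours trans) but makes the finished ring system sensitive to acids and Lewis acids. The cinnamyl alcohol is acid-labile, its double bond excludes hydrogenolysis, and the free ring B phenol is easily oxidised, so the end game must be short and mild. The real difficulty is the absolute configuration at C3, a non-epimerisable carbon without a heteroatom that bears three carbon substituents (C2, C3a of ring A, C9). The key step uses exactly this arrangement: C3 is bonded to C9 and to C2, and C2 (oxygen-bearing, attached to ring B) accommodates positive charge, so the C2–C3 bond can be taken as the double bond of an E stilbene that accepts a formaldehyde-derived carbon at C3 and an oxygen at C2.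

## Logic of the disconnections

13 to 12. No skeletal bond is cut; the terminal carbon of the C5 side chain is taken back from the allylic alcohol to the methyl ester. The enoate tolerates palladium chemistry, strong acid and basic methanol, withdraws electron density from ring A (useful in the key step) and postpones the acid-labile cinnamyl alcohol to the last step. The forward step must reduce 1,2 only, in the presence of two acidic hydroxyl groups.

12 to 11 to 10. The O1–C2 bond is cut and C2 is bonded instead to an oxygen that is tied through one CH2 group to the C9 oxygen, so the dihydrofuran becomes a 1,3-dioxane (11); both phenols are then masked, ring A as acetate and ring B as tert-butyldimethylsilyl ether (10). The cut is made here because this benzylic C–O bond can be formed late under equilibrating conditions: the cation at C2 closes onto the ring A oxygen trans to the C9 arm whatever the earlier configuration at that carbon. The gain is that the five-membered ring and the C2 stereocentre leave the problem and only C3 needs control. The forward step must unmask both phenols without harming the methyl ester, ionise only the benzylic acetal C–O bond, leave C3 untouched and shed the acetal carbon. A benzyl ether on ring B was rejected: the alkenes rule out hydrogenolysis, and a Lewis-acid debenzylation would have to run on the acid-labile 2-aryl dihydrobenzofuran. The silyl ether falls in the same basic methanolysis as the acetate, and the free para phenol then makes the ionisation easy.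

10 to 8 + 9. Three bonds are cut: C3–C9 (C5–C6 of the dioxane), C2–O (C4–O3) and the O–CH2 bond joining two molecules of 9. This returns a flat, achiral E stilbene and a one-carbon feedstock, and removes both stereocentres and the ring in one operation. The forward step must put the new C–C bond on the alkene carbon attached to ring A, choose one face of that carbon, and leave the enoate double bond and the arenes alone. The acetoxy group and enoate on ring A and the para silyloxy group on ring B are placed to bias the regiochemistry.

8 to 7 + 3. The bond between ring A (the later C3a) and the alkene carbon that becomes C3 is cut (Heck coupling). The iodine of 7 sits exactly where that bond is needed, ortho to the masked phenol, and 3 is a terminal styrene, so the E geometry follows from the coupling mechanism. The gain is two benzene building blocks of similar size, each two steps from a commercial aldehyde; an olefination route would need a four-step benzylic phosphonate and the olefination of an unprotected salicylaldehyde phenoxide. The forward step must insert at the terminal carbon of 3 and spare the acetate and the silyl ether.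

7 to 5 + 6, and 5 to 4. The enoate C=C is cut (Wittig olefination with the stabilised ylide 6), then the O–acyl bond. Acetylation comes first so that the aldehyde is not deactivated by a phenoxide. The demand is E selectivity and survival of the aryl acetate and iodide.

3 to 2 to 1. The terminal C=C is cut (methylenation of the aldehyde), then the O–Si bond. The demand is that the ylide base does not attack the aryl silyl ether.

## Other disconnections considered

Alternative 1: The cut is at C2–C3 and O1–C2. O1, C3a and C3 (with C9 attached) come from the ortho-quinone methide A2, and C2 with ring B from the chiral sulfonium ylide A3. In the forward key step A2, formed in the flask, would be attacked at its methide carbon by A3 (C2–C3), and the phenoxide would then displace the sulfide at C2 (O1–C2) to give the bis-silyl bromide A1. A Heck coupling with an acrylate, desilylation and ester reduction would finish.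
- In favour: the ring and both stereocentres arise in one step, and trans selectivity is built into the addition–substitution sequence. The [4+1] annulation of ortho-quinone methides with sulfur ylides, chiral sulfide versions included, is an established reaction type; on precedent this alternative is the better.
- Against it here: A2 has hydrogens next to the exocyclic double bond, and such ortho-quinone methides tautomerise by hydrogen shift to ortho-hydroxystyrenes in competition with capture. A3 is an electron-rich, semi-stabilised benzyl ylide, a less well-behaved class than ester ylides, whose addition can be reversible. The configuration would rest on a stoichiometric chiral sulfide, and the precursor of A2 needs its own multistep preparation.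
- Comparison: both plans need a Heck reaction, so they are equal on that point. The mechanism is polar and stepwise with reagent control, against catalyst control on an achiral alkene in the chosen plan. The step count is similar or one to two steps longer once both partners are counted.

Alternative 2: The cut is at C3–C3a. In the flavanone A5 ring A is bonded to the carbonyl carbon. PhI(OAc)2 (trivalent iodine) with acid in trimethyl orthoformate would functionalise C3 of the enol ether, and ring A would migrate from the carbonyl carbon to C3 as the iodane leaves. The pyranone contracts to the dihydrofuran ester A4, with the former carbonyl carbon as the C9 ester.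
- In favour: the 1,2-aryl shift is stereospecific and precedented on flavanones, so on precedent this alternative is the better. The C2 stereocentre is carried through and governs C3, and the trans ester is also the thermodynamic isomer, so it is equal to the chosen plan on trans control. C9 arrives in place.
- Against it here: an enantioenriched flavanone with this oxygenation must be made first. Flavanones racemise by reversible retro-oxa-Michael ring opening, and the contraction medium is strongly acidic. The electron-rich rings compete for the oxidant, hence the pivalate and the bromide. Dehydrogenation of the heterocycle is a usual side path. Afterwards the C9 ester must be reduced, the side chain added by Heck coupling and the pivalate removed.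
- Comparison: the structure is the same dihydrobenzofuran with C9 at the ester level. The stereochemistry depends on the enantiomeric purity of a configurationally fragile precursor, where the chosen plan creates it on an achiral stilbene. The route is longer by several steps.

Alternative 3: The cut is at C3a–C4 and C7–C7a, two bonds of ring A. The heterocycle with both stereocentres exists first as the butyrolactone A9, whose ketene O,S-acetal A7 is the electron-rich two-carbon partner of the electron-poor 2-pyrone A8. In the forward step the nucleophilic carbon of A7 (later C3a) would bond to C6 of A8 (later C4) and the acetal carbon (later C7a) to C3 of A8 (later C7). Cycloreversion with loss of the lactone bridge and elimination of the sulfur group would aromatise ring A to give A6.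
- In favour: the stereocentres are installed early on a small lactone, where trans is thermodynamically secure and enantioselective entries are well known, and the key step does not touch them. On robustness of stereochemistry this alternative is the better. The regiochemistry of the benzannulation follows from polarity, and no cation is generated at C2.
- Against it here: A7 would have to be made from A9 by thionation and S-methylation, and its ring oxygen is benzylic at C2, so acid or heat can open it. The cycloaddition needs heat, and the methoxy group on A8 lowers its electron demand. Ring A emerges with a C5 ester that must be extended by two carbons (three to four extra steps), whereas the chosen plan carries the three-carbon chain from the start. The methoxymethyl ether must be removed with acid late.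
- Comparison: the route is more linear and clearly longer. The mechanism is a pericyclic cascade with precedent for pyrone benzannulation, equal or better than the chosen key step on that count, but the step economy is worse.

Key step: step 6

Assumption: the sense of induction of the confined acid on a stilbene cannot be derived with certainty from the styrene precedent; the enantiomer of the catalyst (both are made from commercial (R)- or (S)-BINOL) that delivers (5S) in 10 is the one used.

Step 1
Reactants: 1 syringaldehyde (4-hydroxy-3,5-dimethoxybenzaldehyde)
Product: 2 4-[(tert-butyldimethylsilyl)oxy]-3,5-dimethoxybenzaldehyde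
Conditions: t-BuMe2SiCl, imidazole, DMF, 25 °C
Reagents that add atoms: tert-butyldimethylsilyl chloride, CC(C)(C)[Si](C)(C)Cl
Why: Standard silylation of a phenol with the silyl chloride–imidazole pair in DMF; the hindered but acidic 2,6-dimethoxyphenol oxygen reacts and the aldehyde is inert.

Step 2
Reactants: 2 4-[(tert-butyldimethylsilyl)oxy]-3,5-dimethoxybenzaldehyde
Product: 3 tert-butyl(4-ethenyl-2,6-dimethoxyphenoxy)dimethylsilane
Conditions: Ph3PCH3Br, KOt-Bu, THF, 0 → 25 °C
Reagents that add atoms: methyltriphenylphosphonium bromide, C[P+](c1ccccc1)(c1ccccc1)c1ccccc1.[Br-]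
Why: Wittig methylenation of an aromatic aldehyde with the non-stabilised ylide; the ylide is formed before 2 is added so that no free alkoxide meets the aryl silyl ether.

Step 3
Reactants: 4 5-iodovanillin (4-hydroxy-3-iodo-5-methoxybenzaldehyde)
Product: 5 4-formyl-2-iodo-6-methoxyphenyl acetate
Conditions: Ac2O, pyridine, 4-(dimethylamino)pyridine (cat.), CH2Cl2, 25 °C
Reagents that add atoms: acetic anhydride, CC(=O)OC(C)=O
Why: Base-catalysed O-acetylation of the phenol; the acetate masks the oxygen ortho to the iodide and later makes ring A the poorer cation-stabilising ring.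

Step 4
Reactants: 5 4-formyl-2-iodo-6-methoxyphenyl acetate; 6 methyl (triphenylphosphoranylidene)acetate
Product: 7 methyl (E)-3-(4-acetoxy-3-iodo-5-methoxyphenyl)prop-2-enoate
Conditions: CH2Cl2, 25 °C
Reagents that add atoms: none
Why: Wittig olefination with a stabilised ylide, which is E-selective and mild enough to leave the aryl acetate and the aryl iodide untouched.

Step 5
Reactants: 7 methyl (E)-3-(4-acetoxy-3-iodo-5-methoxyphenyl)prop-2-enoate; 3 tert-butyl(4-ethenyl-2,6-dimethoxyphenoxy)dimethylsilane
Product: 8 methyl (E)-3-{4-acetoxy-3-[(E)-2-{4-[(tert-butyldimethylsilyl)oxy]-3,5-dimethoxyphenyl}ethenyl]-5-methoxyphenyl}prop-2-enoate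
Conditions: Pd(OAc)2 (5 mol%), P(o-tol)3 (10 mol%), Et3N, MeCN, 80 °C
Reagents that add atoms: none
Why: Mizoroki–Heck coupling: oxidative addition of the electron-poor aryl iodide to zerovalent palladium, insertion of the terminal styrene at its unsubstituted carbon and syn β-hydride elimination should give the E stilbene. The internal enoate double bond of 7 is a far poorer acceptor than the terminal alkene of 3, and dry triethylamine should not cleave the acetate or the silyl ether.

Step 6
Reactants: 8 methyl (E)-3-{4-acetoxy-3-[(E)-2-{4-[(tert-butyldimethylsilyl)oxy]-3,5-dimethoxyphenyl}ethenyl]-5-methoxyphenyl}prop-2-enoate; 9 formaldehyde (used as paraformaldehyde; two molecules are incorporated)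
Product: 10 methyl (E)-3-{4-acetoxy-3-[(4S,5S)-4-{4-[(tert-butyldimethylsilyl)oxy]-3,5-dimethoxyphenyl}-1,3-dioxan-5-yl]-5-methoxyphenyl}prop-2-enoate
Conditions: (CH2O)n (6 equiv), chiral IDPi acid HN[P(=NSO2CF3)(O2C20H10Ar2)]2 (BINOL-derived, Ar = 3,5-(CF3)2C6H3, 5 mol%), cyclohexane/CHCl3, 25 °C
Reagents that add atoms: none
Why: Proposed new method: inside the chiral pocket the acid activates a formaldehyde oligomer as an oxocarbenium ion (formally HOCH2OCH2+), whose carbon bonds to the alkene carbon attached to ring A while positive charge develops on the carbon attached to ring B, and the hemiacetal oxygen then closes onto that carbon from the same face in one concerted, asynchronous event. The closest known reaction type is the catalytic asymmetric intermolecular Prins reaction of terminal styrenes with paraformaldehyde, which gives 4-aryl-1,3-dioxanes under confined chiral imidodiphosphorimidate-type acids; a 1,2-diaryl alkene has not been used in it. The one ring closed is the 1,3-dioxane, by a formal [4+2] union of the C–O–C–O unit of the formaldehyde dimer with the two alkene carbons, C5–C6 leading and C4–O3 completing the six-membered ring. C5 (S, the later C3) is set by the chiral counter-anion, which decides the face of the ring A alkene carbon that meets the electrophile. C4 (S) follows from suprafacial addition across the E double bond, so it is fixed by alkene geometry; as C4 is reset in step 7, only C5 has to be right. Regioselectivity (C–C bond at the ring A carbon) is secured by the substrate: ring B with its para silyloxy oxygen stabilises the developing cation, while ring A is deactivated by the ortho acetoxy group and the meta enoate. Chemoselectivity is secured by the electron-poor enoate double bond, which oxocarbenium ions do not attack, and by the confinement of the acid, which disfavours hydroxymethylation of the arenes.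

Step 7
Reactants: 10 methyl (E)-3-{4-acetoxy-3-[(4S,5S)-4-{4-[(tert-butyldimethylsilyl)oxy]-3,5-dimethoxyphenyl}-1,3-dioxan-5-yl]-5-methoxyphenyl}prop-2-enoate
Product: 12 methyl (E)-3-[(2R,3S)-2-(4-hydroxy-3,5-dimethoxyphenyl)-3-(hydroxymethyl)-7-methoxy-2,3-dihydro-1-benzofuran-5-yl]prop-2-enoate, via bisphenol dioxane 11 (not isolated)
Conditions: K2CO3 (3 equiv), MeOH/THF, 25 °C, argon; then HCl (1.25 M in MeOH, to pH 1), 25 → 40 °C
Reagents that add atoms: none
Why: Carbonate in methanol transesterifies the aryl acetate and cleaves the aryl silyl ether (methanolysis leaves the methyl ester unchanged), giving 11. On acidification the benzylic acetal oxygen at C4 leaves to give a para-hydroxybenzylic cation stabilised by the free ring B phenol, which the ortho phenol of ring A traps in a 5-exo closure while the acetal carbon is lost to the solvent; this is the acid-catalysed benzylic transetherification known for phenolic 1,2-diarylpropane-1,3-diol derivatives closing to phenylcoumarans. C3 (the former C5) is untouched, and C2 is set trans to the C9 arm because closure places ring B and the hydroxymethyl group on opposite faces and any cis isomer can re-ionise.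

Step 8
Reactants: 12 methyl (E)-3-[(2R,3S)-2-(4-hydroxy-3,5-dimethoxyphenyl)-3-(hydroxymethyl)-7-methoxy-2,3-dihydro-1-benzofuran-5-yl]prop-2-enoate
Product: 13 (E)-3-[(2R,3S)-2-(4-hydroxy-3,5-dimethoxyphenyl)-3-(hydroxymethyl)-7-methoxy-2,3-dihydro-1-benzofuran-5-yl]prop-2-en-1-ol
Conditions: i-Bu2AlH (6 equiv), THF/toluene, −78 → 0 °C; then aqueous KNaC4H4O6
Reagents that add atoms: none
Why: Standard 1,2-reduction of a cinnamate ester to the cinnamyl alcohol with diisobutylaluminium hydride; the excess reagent first converts the two acidic hydroxyl groups into aluminium alkoxides, and neither stereocentre is affected.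

## Compound list

1 | syringaldehyde (4-hydroxy-3,5-dimethoxybenzaldehyde) | COc1cc(C=O)cc(OC)c1O | starting material
2 | 4-[(tert-butyldimethylsilyl)oxy]-3,5-dimethoxybenzaldehyde | COc1cc(C=O)cc(OC)c1O[Si](C)(C)C(C)(C)C | intermediate
3 | tert-butyl(4-ethenyl-2,6-dimethoxyphenoxy)dimethylsilane | COc1cc(C=C)cc(OC)c1O[Si](C)(C)C(C)(C)C | intermediate
4 | 5-iodovanillin (4-hydroxy-3-iodo-5-methoxybenzaldehyde) | COc1cc(C=O)cc(I)c1O | starting material
5 | 4-formyl-2-iodo-6-methoxyphenyl acetate | COc1cc(C=O)cc(I)c1OC(C)=O | intermediate
6 | methyl (triphenylphosphoranylidene)acetate | COC(=O)C=P(c1ccccc1)(c1ccccc1)c1ccccc1 | starting material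
7 | methyl (E)-3-(4-acetoxy-3-iodo-5-methoxyphenyl)prop-2-enoate | COC(=O)/C=C/c1cc(I)c(OC(C)=O)c(OC)c1 | intermediate
8 | methyl (E)-3-{4-acetoxy-3-[(E)-2-{4-[(tert-butyldimethylsilyl)oxy]-3,5-dimethoxyphenyl}ethenyl]-5-methoxyphenyl}prop-2-enoate | COc1cc(/C=C/c2cc(/C=C/C(=O)OC)cc(OC)c2OC(C)=O)cc(OC)c1O[Si](C)(C)C(C)(C)C | intermediate
9 | formaldehyde (used as paraformaldehyde) | C=O | starting material
10 | methyl (E)-3-{4-acetoxy-3-[(4S,5S)-4-{4-[(tert-butyldimethylsilyl)oxy]-3,5-dimethoxyphenyl}-1,3-dioxan-5-yl]-5-methoxyphenyl}prop-2-enoate | COc1cc([C@H]2OCOC[C@@H]2c3cc(/C=C/C(=O)OC)cc(OC)c3OC(C)=O)cc(OC)c1O[Si](C)(C)C(C)(C)C | intermediate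
11 | methyl (E)-3-{4-hydroxy-3-[(4S,5S)-4-(4-hydroxy-3,5-dimethoxyphenyl)-1,3-dioxan-5-yl]-5-methoxyphenyl}prop-2-enoate | COc1cc([C@H]2OCOC[C@@H]2c3cc(/C=C/C(=O)OC)cc(OC)c3O)cc(OC)c1O | intermediate
12 | methyl (E)-3-[(2R,3S)-2-(4-hydroxy-3,5-dimethoxyphenyl)-3-(hydroxymethyl)-7-methoxy-2,3-dihydro-1-benzofuran-5-yl]prop-2-enoate | COc1cc([C@@H]2Oc3c(OC)cc(/C=C/C(=O)OC)cc3[C@H]2CO)cc(OC)c1O | intermediate
13 | (E)-3-[(2R,3S)-2-(4-hydroxy-3,5-dimethoxyphenyl)-3-(hydroxymethyl)-7-methoxy-2,3-dihydro-1-benzofuran-5-yl]prop-2-en-1-ol | COc1cc([C@@H]2Oc3c(OC)cc(/C=C/CO)cc3[C@H]2CO)cc(OC)c1O | target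

## Step count and least certain steps

Total: 8 steps (step 7 is a one-flask, two-stage operation). Longest linear sequence: 6 steps (4 → 5 → 7 → 8 → 10 → 12 → 13; the branch from 1 is equally long).

**Step 6 (key step).** The most likely failure is insufficient reactivity. A 1,2-diaryl alkene is more hindered than a terminal styrene, and the para oxygen of ring B is twisted out of conjugation by its two methoxy neighbours, so the alkene is only moderately nucleophilic and the confined pocket may not turn it over. Forcing the reaction with a stronger or more open acid would erode enantiofacial control and invite hydroxymethylation of ring B, loss of the silyl group or a stepwise cationic path. A stepwise path alone would cost only the C4 configuration, which step 7 resets; loss of facial control at C5 cannot be repaired.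

Fallback (known chemistry; sets out from 7 and 2, rejoins at 12):
- Negishi-type coupling of 7 with the Reformatsky reagent BrZnCH2CO2t-Bu (Pd(dba)2, P(t-Bu)3, THF, 25 °C) gives tert-butyl 2-{2-acetoxy-3-methoxy-5-[(E)-3-methoxy-3-oxoprop-1-en-1-yl]phenyl}acetate F1.
- CF3CO2H in CH2Cl2 frees the arylacetic acid F2.
- Activation as the mixed pivalic anhydride (t-BuCOCl, Et3N) and acylation of (4R)-4-benzyl-1,3-oxazolidin-2-one (LiCl) gives the imide F3.
- The Evans syn-aldol reaction of its dibutylboron enolate (n-Bu2BOTf, i-Pr2NEt, CH2Cl2, −78 → 0 °C) with 2 gives the β-hydroxy imide F4; the auxiliary fixes the carbon that becomes C3.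
- NaBH4 in THF–water removes the auxiliary reductively and leaves the enoate alone, giving the 1,3-diol F5.
- F5 is submitted to the conditions of step 7, which remove acetate and silyl ether and close the dihydrofuran ring trans through the benzylic cation, giving 12.

This costs six operations from 7 in place of three and uses a stoichiometric auxiliary.

**Step 7.** The most likely failure is fragmentation of the benzylic cation in the acid stage. The C9 carbon can be lost as formaldehyde, regenerating a stilbene, or a proton can be lost from C3 with aromatisation to a benzofuran, which would destroy the stereocentre. A second risk is incomplete cleavage of the hindered aryl silyl ether in the basic stage.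

Fallback (sets out from 10, rejoins at 12): the order of events is inverted so that the ionising species is the silyl ether and silicon is removed by fluoride.
- NH3 in MeOH at 0 °C removes only the acetate, giving the silyl-protected phenol dioxane F6.
- BF3·OEt2 in CH2Cl2 (−40 → 0 °C, then aqueous NaHCO3) ionises the benzylic acetal C–O bond under aprotic conditions; ring A phenol closes the ring to give the silyl-protected dihydrobenzofuran F7.
- n-Bu4NF buffered with AcOH in THF at 0 °C gives 12.

**Step 5.** The most likely failure is erosion of regiocontrol in the insertion: aryl transfer to the internal carbon of the electron-rich styrene would give a 1,1-diarylethene. Slow solvolysis of the acetate or silyl ether in hot amine and thermal polymerisation of 3 are further drains.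

Fallback (sets out from 2, rejoins at 8): the stilbene is made by carbonyl olefination, which fixes the connectivity.
- NaBH4 in MeOH reduces 2 to the benzylic alcohol F8.
- An Appel reaction (CBr4, PPh3) gives the benzylic bromide F9.
- A Michaelis–Arbuzov reaction with P(OEt)3 at 120 °C gives the diethyl benzylphosphonate F10.
- Separately, Heck coupling of commercial 5-bromo-2-hydroxy-3-methoxybenzaldehyde with methyl acrylate (Pd(OAc)2, P(o-tol)3, Et3N, DMF, 100 °C) gives the hydroxy aldehyde F11.
- Horner–Wadsworth–Emmons olefination of F11 with the lithium salt of F10 (LiN(SiMe3)2, 2.2 equiv, THF, −78 → 0 °C) gives the E hydroxystilbene F12.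
- Acetylation (Ac2O, pyridine) gives 8.

## Further compounds

F1 | step 6 | tert-butyl 2-{2-acetoxy-3-methoxy-5-[(E)-3-methoxy-3-oxoprop-1-en-1-yl]phenyl}acetate | COC(=O)/C=C/c1cc(CC(=O)OC(C)(C)C)c(OC(C)=O)c(OC)c1
F2 | step 6 | 2-{2-acetoxy-3-methoxy-5-[(E)-3-methoxy-3-oxoprop-1-en-1-yl]phenyl}acetic acid | COC(=O)/C=C/c1cc(CC(=O)O)c(OC(C)=O)c(OC)c1
F3 | step 6 | methyl (E)-3-(4-acetoxy-3-{2-[(4R)-4-benzyl-2-oxo-1,3-oxazolidin-3-yl]-2-oxoethyl}-5-methoxyphenyl)prop-2-enoate | COC(=O)/C=C/c1cc(CC(=O)N2[C@H](Cc3ccccc3)COC2=O)c(OC(C)=O)c(OC)c1
F4 | step 6 | methyl (E)-3-{4-acetoxy-3-[(2R,3R)-1-[(4R)-4-benzyl-2-oxo-1,3-oxazolidin-3-yl]-3-{4-[(tert-butyldimethylsilyl)oxy]-3,5-dimethoxyphenyl}-3-hydroxy-1-oxopropan-2-yl]-5-methoxyphenyl}prop-2-enoate | COC(=O)/C=C/c1cc([C@@H](C(=O)N2[C@H](Cc3ccccc3)COC2=O)[C@@H](O)c4cc(OC)c(O[Si](C)(C)C(C)(C)C)c(OC)c4)c(OC(C)=O)c(OC)c1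
F5 | step 6 | methyl (E)-3-{4-acetoxy-3-[(1R,2S)-1-{4-[(tert-butyldimethylsilyl)oxy]-3,5-dimethoxyphenyl}-1,3-dihydroxypropan-2-yl]-5-methoxyphenyl}prop-2-enoate | COC(=O)/C=C/c1cc([C@@H](CO)[C@@H](O)c2cc(OC)c(O[Si](C)(C)C(C)(C)C)c(OC)c2)c(OC(C)=O)c(OC)c1
F6 | step 7 | methyl (E)-3-{3-[(4S,5S)-4-{4-[(tert-butyldimethylsilyl)oxy]-3,5-dimethoxyphenyl}-1,3-dioxan-5-yl]-4-hydroxy-5-methoxyphenyl}prop-2-enoate | COc1cc([C@H]2OCOC[C@@H]2c3cc(/C=C/C(=O)OC)cc(OC)c3O)cc(OC)c1O[Si](C)(C)C(C)(C)C
F7 | step 7 | methyl (E)-3-[(2R,3S)-2-{4-[(tert-butyldimethylsilyl)oxy]-3,5-dimethoxyphenyl}-3-(hydroxymethyl)-7-methoxy-2,3-dihydro-1-benzofuran-5-yl]prop-2-enoate | COc1cc([C@@H]2Oc3c(OC)cc(/C=C/C(=O)OC)cc3[C@H]2CO)cc(OC)c1O[Si](C)(C)C(C)(C)C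
F8 | step 5 | {4-[(tert-butyldimethylsilyl)oxy]-3,5-dimethoxyphenyl}methanol | COc1cc(CO)cc(OC)c1O[Si](C)(C)C(C)(C)C
F9 | step 5 | [4-(bromomethyl)-2,6-dimethoxyphenoxy](tert-butyl)dimethylsilane | COc1cc(CBr)cc(OC)c1O[Si](C)(C)C(C)(C)C
F10 | step 5 | diethyl {4-[(tert-butyldimethylsilyl)oxy]-3,5-dimethoxybenzyl}phosphonate | CCOP(=O)(Cc1cc(OC)c(O[Si](C)(C)C(C)(C)C)c(OC)c1)OCC
F11 | step 5 | methyl (E)-3-(3-formyl-4-hydroxy-5-methoxyphenyl)prop-2-enoate | COC(=O)/C=C/c1cc(C=O)c(O)c(OC)c1
F12 | step 5 | methyl (E)-3-{3-[(E)-2-{4-[(tert-butyldimethylsilyl)oxy]-3,5-dimethoxyphenyl}ethenyl]-4-hydroxy-5-methoxyphenyl}prop-2-enoate | COc1cc(/C=C/c2cc(/C=C/C(=O)OC)cc(OC)c2O)cc(OC)c1O[Si](C)(C)C(C)(C)C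
A1 | alternative 1 | (2R,3S)-5-bromo-3-{[(tert-butyldimethylsilyl)oxy]methyl}-2-{4-[(tert-butyldimethylsilyl)oxy]-3,5-dimethoxyphenyl}-7-methoxy-2,3-dihydro-1-benzofuran | COc1cc([C@@H]2Oc3c(OC)cc(Br)cc3[C@H]2CO[Si](C)(C)C(C)(C)C)cc(OC)c1O[Si](C)(C)C(C)(C)C
A2 | alternative 1 | (6E)-4-bromo-6-{2-[(tert-butyldimethylsilyl)oxy]ethylidene}-2-methoxycyclohexa-2,4-dien-1-one | O=C1C(OC)=CC(Br)=C/C1=C\CO[Si](C)(C)C(C)(C)C
A3 | alternative 1 | {4-[(tert-butyldimethylsilyl)oxy]-3,5-dimethoxyphenyl}[(2R,5R)-2,5-dimethylthiolan-1-ium-1-yl]methanide (example of a chiral sulfide; its antipode if the sense of induction requires) | C[C@@H]1CC[C@@H](C)[S+]1[CH-]c1cc(OC)c(O[Si](C)(C)C(C)(C)C)c(OC)c1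
A4 | alternative 2 | methyl (2R,3R)-5-bromo-2-[3,5-dimethoxy-4-(pivaloyloxy)phenyl]-7-methoxy-2,3-dihydro-1-benzofuran-3-carboxylate | COc1cc([C@@H]2Oc3c(OC)cc(Br)cc3[C@H]2C(=O)OC)cc(OC)c1OC(=O)C(C)(C)C
A5 | alternative 2 | 4-[(2R)-6-bromo-8-methoxy-4-oxo-3,4-dihydro-2H-chromen-2-yl]-2,6-dimethoxyphenyl 2,2-dimethylpropanoate | COc1cc([C@H]2CC(=O)c3cc(Br)cc(OC)c3O2)cc(OC)c1OC(=O)C(C)(C)C
A6 | alternative 3 | methyl (2R,3S)-2-[3,5-dimethoxy-4-(methoxymethoxy)phenyl]-7-methoxy-3-{[(triisopropylsilyl)oxy]methyl}-2,3-dihydro-1-benzofuran-5-carboxylate | COc1cc([C@@H]2Oc3c(OC)cc(C(=O)OC)cc3[C@H]2CO[Si](C(C)C)(C(C)C)C(C)C)cc(OC)c1OCOC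
A7 | alternative 3 | {[(2R,3S)-2-[3,5-dimethoxy-4-(methoxymethoxy)phenyl]-5-(methylsulfanyl)-2,3-dihydrofuran-3-yl]methoxy}triisopropylsilane | COc1cc([C@@H]2OC(SC)=C[C@H]2CO[Si](C(C)C)(C(C)C)C(C)C)cc(OC)c1OCOC
A8 | alternative 3 | methyl 3-methoxy-2-oxo-2H-pyran-5-carboxylate | COC(=O)C1=COC(=O)C(OC)=C1
A9 | alternative 3 | (4S,5R)-5-[3,5-dimethoxy-4-(methoxymethoxy)phenyl]-4-{[(triisopropylsilyl)oxy]methyl}oxolan-2-one | COc1cc([C@@H]2OC(=O)C[C@H]2CO[Si](C(C)C)(C(C)C)C(C)C)cc(OC)c1OCOC
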